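Locants used throughout: C1 is the quaternary ring-fusion carbon that bears the methyl group; the five-membered ring is C1–C2–C3–C4–C5 and the seven-membered ring is C5–C6–C7–C8–C9–C10–C1. β is the face of the C1 methyl group, α the opposite face.

## Analysis of the target

Target 22 is a cis-fused bicyclo[5.3.0]decene (hydroazulene of the daucane type): a cyclopentane C1–C5 fused along C1–C5 to a cycloheptene with the C7=C8 double bond and a methyl group on C8. It has six stereocentres, in this numbering 1S (quaternary, methyl), 3S (acetoxy), 4R (tertiary hydroxyl and isopropyl), 5R (ring-fusion hydrogen), 6S (4-hydroxybenzoyloxy) and 10S (hydroxyl). The C1 methyl, H5, the C3 acetoxy, the C4 hydroxyl and the C10 hydroxyl all lie on the β-face; the isopropyl group and the C6 ester oxygen are α, so the C3/C4 oxygens form a cis-diol and C6 and C10 both leave the cyclopentane on its α-face. Sensitive groups are the allylic aryl ester at C6 (ionisation, transposition), the secondary acetate next to a free tertiary alcohol, the free phenol, and the C4 oxygen, which is β to C6 and therefore prone to retro-aldol cleavage or elimination whenever C6 is a ketone. The difficulty lies in five contiguous stereocentres around the ring fusion (one quaternary), in the seven-membered ring, and in telling four oxygen functions apart (two different esters, two free hydroxyls). The strategy rests on reading C6–C7=C8(CH3)–C9 as a 3-methylbut-2-enoyl ketone on C5 whose γ-methyl becomes C9, and C10 as the carbinol from a non-enolisable aldehyde on C1; joining C9 to C10 by a vinylogous aldol addition closes the seven-membered ring with every ring carbon and oxygen at its final or penultimate oxidation level.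

## Retrosynthetic reasoning

**Esters and protecting groups (22 ← 21 ← 17 + 20).** The last step only removes two silyl groups from 21, one on the C10 oxygen and one on the phenol, so the final operation is a neutral fluoride treatment that cannot disturb the allylic ester or the acetate. The C6–O acyl bond of 21 is cut next, giving allylic alcohol 17 and the silyl-protected acid 20, which comes from 18 by way of 19. The C3 acetate is deliberately not introduced at this stage; it is carried from before the ring closure (see below), so no cyclic ketal has to be removed with acid once the ionisable allylic ester is present.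

**C6 stereocentre (17 ← 16 ← 15).** The C6 carbinol of 17 is traced to the C6 enone of 16 by a 1,2-reduction in which hydride has to enter from the convex β-face of the cis-fused bicycle. The C10 hydroxyl of 15 is silylated first (16) so that only one secondary alcohol is free when the aryl ester is made.

**Key disconnection C9–C10 (15 ← 13).** Cutting C9–C10 opens the seven-membered ring to the cyclopentane keto-aldehyde 13. The cut is placed here because the aldehyde on quaternary C1 cannot enolise, the γ-methyl of the enone is the only accessible acidic position, and the bond formation gives back the C6 enone with C7=C8 and the C8 methyl in place. The forward reaction must run through the silyl dienol ether 14, add through its γ-carbon, and set C10 with the hydroxyl on the β-face.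

**C3/C4 diol and acetate (13 ← 12 ← 11).** The acetate is removed to diol 12, and the cis-diol is traced to the C3=C4 alkene of 11. A cis-dihydroxylation anti to the adjacent C5 acyl group puts both oxygens on the β-face and the isopropyl group on the α-face. At this point C7=C8 is conjugated to the C6 ketone and therefore unreactive towards the electrophilic oxidant, so the only electron-rich alkene is C3=C4. The tertiary C4 hydroxyl stays free in 13 and is masked only transiently, as the trimethylsilyl ether in 14, inside the key step.

**Keto-aldehyde from a lactone (11 ← 10 ← 9 ← 8).** Both carbonyl groups of 11 are traced, via hydroxy enone 10 and diol 9, to the cis-fused γ-lactone 8, in which C10 is the lactone carbonyl and C6 the lactone carbinol. The lactone is the stereochemical device of the route: it can only exist when C6 and C10 are cis on the cyclopentane, and it keeps C5 from epimerising while the ring is functionalised.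

**Isopropyl alkene (8 ← 7 ← 5).** The C3=C4 alkene of 8 with its isopropyl group is traced to the C4 ketone of 5 through enolate 6 and enol triflate 7. Kinetic enolisation goes to the C3 methylene because C5 is a hindered ring-fusion methine, and cross-coupling replaces the triflate by isopropyl with the alkene position fixed.

**Cyclopentane and quaternary centre (5 ← 1 + 2).** Keto-lactone 5 is cut at C1–CH3, C5–C6 and the lactone C–O bond. A catalytic enantioselective conjugate addition of a methyl group to the ester-bearing enone 1 creates C1, the resulting zinc enolate 3 is trapped at C5 by aldehyde 2, and the aldolate 4 closes the lactone. Adding methyl to an enone that already carries C10 as an ester, rather than adding a C10 precursor to a methyl enone, has three advantages: C10 arrives without an extra alkene that would compete in later oxidations, it provides the acyl group for the lactone lock, and the enolate is a zinc enolate that is reliable in aldol trapping.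

## Alternatives that were turned down

**Alternative 1:** The cyclopentene is disconnected at C1–C2 and C4–C5, giving the seven-membered enone A1 and the allenylsilane A2. In the forward step TiCl4 would promote a (3+2) annulation: the CH2 terminus of A2 adds to the β-carbon C1 of A1, silicon shifts, and the enolate carbon C5 captures the vinyl cation to give the bicyclic vinylsilane A3.
- For: it is convergent, forms two C–C bonds, the quaternary centre and the cis ring fusion in one operation, and the C10 silyloxy group next to C1 could steer the facial approach.
- Against: C1 of A1 is a fully substituted β-carbon flanked by the silyloxy-bearing C10, which is the slow case for attack by a weak π-nucleophile, and A2 carries a branched group on its silicon-bearing carbon.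
- Against: A3 arrives with C7–C9 as plain methylenes, so the C8 methyl and the C7=C8 alkene would need a dehydrogenation, a methyl addition and a second dehydrogenation. The C3=C4 bond of A3 is a tetrasubstituted vinylsilane that still has to be turned into the cis-diol.
- Comparison: on convergence and on making the quaternary centre and ring fusion together this alternative is stronger. The chosen strategy offers a seven-membered ring that is formed with its methyl group, alkene and both oxygens, so only redox and protecting-group steps follow the closure.

**Alternative 2:** The C1–C5 bond is disconnected to the trans-fused decalin A4, in which C1 is bonded to the carbinol carbon C6 and C5 carries a mesylate. KOt-Bu would trigger a semipinacol shift in A4: C1 migrates from C6 to C5 with inversion at C5 while C6 becomes the ketone, giving the hydroazulenone A5.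
- For: the decalin skeleton of A4 belongs to the family reached by proline-catalysed Robinson annulation in either enantiomeric series, which settles the absolute configuration of C1 cheaply. The antiperiplanar migration is stereospecific, so the cis fusion and C5 are guaranteed, and the C6 and C10 oxygens are in place in A5.
- Against: A4 needs a cis-hydroxy mesylate with an equatorial leaving group on a trans-decalin, which costs several stereocontrolled steps.
- Against: A5 lacks the C8 methyl, the C7=C8 alkene, the C3 oxygen and the isopropyl group. Adding isopropyl to the C4 ketone would have to occur from the concave α-face, against the steric bias.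
- Comparison: this alternative is stronger on absolute stereocontrol and on the certainty of the ring-forming event. The chosen strategy is much shorter after ring formation and sets the cyclopentane stereocentres on a monocyclic system by a lactone lock and a dihydroxylation.

**Alternative 3:** The C5–C6 bond is disconnected to the cyclopentenyl allylsilane A6, which carries a (Z)-enal chain on C1. BF3·OEt2 would activate the aldehyde of A6, and the allylsilane would attack through C5 anti to silicon, closing the seven-membered ring and moving the ring alkene to C3=C4. The product of this closure is the bicyclic allylic alcohol A7.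
- For: it forms the ring and two stereocentres (C5, C6) at once. A7 carries C6 directly as the alcohol, so no enone reduction is needed, has C7=C8 and the C8 methyl in place, and has C3=C4 ready for dihydroxylation from the convex face. On stereocentre count and oxidation-state economy it is as strong as or stronger than the chosen closure.
- Against: the enal of A6 must be and stay (Z), and Lewis acids isomerise enals to the (E) form, which cannot close. Conjugate attack of C5 on C8 would close a five-membered ring instead.
- Against: A6 needs a stereodefined allylic silane in addition to the quaternary centre and C10. The later dihydroxylation of A7 would have to distinguish two trisubstituted alkenes, C3=C4 and C7=C8.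
- Comparison: the chosen strategy sets one stereocentre fewer in its key step and needs the extra reduction at C6. In return its precursor is short, no (Z)-alkene has to be preserved, and the dihydroxylation is done while C7=C8 is deactivated by conjugation, a distinction that A7 does not offer.

Key step: step 9

Assumption: methyl 3-oxocyclopent-1-ene-1-carboxylate (1) is taken as a purchasable building block.
Assumption: the C6 carbinol centre in 4–9 is not controlled and is destroyed in step 5, so both C6 epimers are carried forward together.

## Route

Step 1
Reactants: 1 methyl 3-oxocyclopent-1-ene-1-carboxylate; 2 3-methylbut-2-enal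
Product: 5 cis-fused keto-lactone (C6 epimers), via methylzinc enolate 3 (not isolated), via methylzinc aldolate 4 (not isolated)
Conditions: Me2Zn (3 equiv), Cu(OTf)2 (2.5 mol %), chiral sulfonate-bearing imidazolinium salt (NHC precursor, 5 mol %), t-BuOMe, −30 °C; 2 (1.3 equiv), −78 → 23 °C; aq. NH4Cl
Reagents that add atoms: dimethylzinc, C[Zn]C
Why: Copper-catalysed enantioselective conjugate addition of a dialkylzinc to a β-alkoxycarbonyl enone sets the quaternary C1 under ligand control (the ligand enantiomer that gives the S centre is used) and leaves the regiodefined zinc enolate 3, which adds to aldehyde 2 at C5. Only the aldolate whose side chain is cis to the ester can close the γ-lactone, and the aldol step is reversible on warming, so lactonisation is expected to fix the cis relationship of C6 and C10 (5R).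

Step 2
Reactants: 5 cis-fused keto-lactone
Product: 7 enol triflate (C3=C4), via lithium enolate 6 (not isolated)
Conditions: LiN(i-Pr)2 (1.1 equiv), THF, −78 °C; Comins' reagent (1.2 equiv), −78 → −20 °C; aq. NH4Cl
Reagents that add atoms: N-(5-chloropyridin-2-yl)-N-(trifluoromethylsulfonyl)trifluoromethanesulfonamide (Comins' reagent), O=S(=O)(N(c1ccc(Cl)cn1)S(=O)(=O)C(F)(F)F)C(F)(F)F
Why: Kinetic deprotonation takes the C3 methylene rather than the hindered ring-fusion methine C5 (the lactone has no α-hydrogen), and O-triflation of the lithium enolate occurs at low temperature. No stereocentre is touched, and the cis-fused lactone cannot epimerise at C5.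

Step 3
Reactants: 7 enol triflate
Product: 8 isopropyl alkene lactone
Conditions: i-PrZnBr (2 equiv), PdCl2(dppf) (5 mol %), THF, 23 → 50 °C
Reagents that add atoms: isopropylzinc bromide, CC(C)[Zn]Br
Why: Negishi cross-coupling of an alkenyl triflate with a secondary alkylzinc halide; the wide bite angle of dppf favours reductive elimination over β-hydride elimination, and the lactone is inert to the organozinc.

Step 4
Reactants: 8 isopropyl alkene lactone
Product: 9 diol (C6 allylic alcohol, C10 primary alcohol)
Conditions: LiAlH4 (1.5 equiv), THF, 0 °C; H2O, aq. NaOH
Reagents that add atoms: none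
Why: Hydride reduction of the lactone to the 1,4-diol; the two isolated alkenes are inert and no stereocentre on the ring is affected.

Step 5
Reactants: 9 diol
Product: 10 hydroxy enone
Conditions: MnO2 (activated, 20 equiv), CH2Cl2, 23 °C
Reagents that add atoms: none
Why: MnO2 oxidises only the allylic C6 alcohol, which removes the uncontrolled C6 centre and conjugates C7=C8 to the ketone. The neutral heterogeneous conditions are chosen so that C3=C4 does not move into conjugation and C5 does not epimerise. Oxidising C6 before C10 also prevents the C6 hydroxyl from trapping the later aldehyde as a lactol that would be oxidised back to lactone 8.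

Step 6
Reactants: 10 hydroxy enone
Product: 11 keto-aldehyde
Conditions: Dess–Martin periodinane (1.3 equiv), NaHCO3, CH2Cl2, 0 → 23 °C
Reagents that add atoms: none
Why: Buffered Dess–Martin oxidation of the neopentyl primary alcohol gives the aldehyde on quaternary C1, which has no α-hydrogen and cannot enolise.

Step 7
Reactants: 11 keto-aldehyde
Product: 12 3β,4β-diol
Conditions: OsO4 (2 mol %), N-methylmorpholine N-oxide (1.3 equiv), acetone/H2O, 0 → 23 °C; aq. Na2SO3
Reagents that add atoms: osmium tetroxide (catalytic oxygen carrier), O=[Os](=O)(=O)=O; N-methylmorpholine N-oxide, C[N+]1([O-])CCOCC1; water, O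
Why: Catalytic cis-dihydroxylation (Upjohn conditions) attacks only the electron-rich C3=C4 alkene, since C7=C8 is part of the enone. The oxidant approaches anti to the allylic C5 acyl group, on the face of H5 and the C1 methyl, which sets 3S and 4R with both hydroxyls β and the isopropyl group α.

Step 8
Reactants: 12 3β,4β-diol
Product: 13 3β-acetate keto-aldehyde
Conditions: Ac2O (1.5 equiv), pyridine, DMAP (10 mol %), CH2Cl2, 0 → 23 °C
Reagents that add atoms: acetic anhydride, CC(=O)OC(C)=O
Why: DMAP-catalysed acetylation takes the secondary C3 hydroxyl; the tertiary C4 hydroxyl, flanked by the isopropyl group, is inert under these conditions.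

Step 9
Reactants: 13 3β-acetate keto-aldehyde
Product: 15 bicyclic hydroxy enone, via bis-silylated dienol ether 14 (not isolated)
Conditions: TMSOTf (2.3 equiv), Et3N (2.6 equiv), CH2Cl2 (0.01 M), 0 °C; BF3·OEt2 (3 equiv), −78 → 0 °C; aq. NaHCO3; 1 M HCl, THF, 0 °C
Reagents that add atoms: none
Why: Soft enolisation silylates the tertiary C4 hydroxyl and removes a γ-methyl proton of the O-silylated enone (the α′-position C5 is a hindered methine between C1 and C4), giving the 2-siloxydiene 14; BF3·OEt2 then activates the non-enolisable C10 aldehyde, the terminal CH2 (C9) adds to it to form C9–C10, and loss of silicon restores the conjugated C6 enone with C7=C8 in place. The closest known reaction type is the intramolecular vinylogous Mukaiyama aldol addition of a silyl dienol ether to an aldehyde. The seven-membered ring closes in a 7-exo-trig mode with respect to the aldehyde, with the whole dienol unit inside the forming ring; the competing attack through C7 would be a 5-(enolendo)-exo-trig closure, which is stereoelectronically disfavoured and adds to the inherent γ-preference of silyl dienol ethers. Closure requires the dienol ether isomer with C5 and C8 cis across C6=C7, whereas the kinetically formed isomer should have them trans; the two are expected to interconvert through reversible γ-protonation by the triethylammonium triflate left in the flask, so that the reaction drains through the only isomer able to cyclise. The cis relationship of the acyl and formyl groups has been fixed since 5, so no epimerisation at C5 is needed. The new C10 stereocentre is controlled by the adjacent quaternary C1 and the cis ring fusion: the Lewis-acid-bound oxygen should point to the convex face, syn to the C1 methyl, giving the 10β-alcohol (10S). The step needs chemoselective γ-enolisation and survival of the acetate and of the β-silyloxy ketone, which the low temperature and the absence of an accessible α-proton should secure.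

Step 10
Reactants: 15 bicyclic hydroxy enone
Product: 16 10β-triethylsilyl ether
Conditions: Et3SiCl (1.5 equiv), imidazole (3 equiv), DMAP (cat.), DMF, 23 °C
Reagents that add atoms: chlorotriethylsilane, CC[Si](Cl)(CC)CC
Why: Silylation with a silyl chloride and imidazole takes the secondary C10 hydroxyl; tertiary alcohols such as C4–OH do not react under these conditions.

Step 11
Reactants: 16 10β-triethylsilyl ether
Product: 17 6α-allylic alcohol
Conditions: NaBH4 (1.5 equiv), CeCl3·7H2O (1.5 equiv), MeOH, −78 → −40 °C
Reagents that add atoms: none
Why: Luche reduction gives clean 1,2-reduction of the enone and leaves the acetate alone. Hydride should enter from the convex β-face (syn to H5, away from the five-membered ring and the α-isopropyl group on C4), giving the 6α-alcohol (6S).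

Step 12
Reactants: 18 4-hydroxybenzoic acid
Product: 20 4-(tert-butyldimethylsilyloxy)benzoic acid, via silyl ester 19 (not isolated)
Conditions: t-BuMe2SiCl (2.5 equiv), imidazole (5 equiv), DMF, 23 °C; AcOH/THF/H2O, 23 °C
Reagents that add atoms: tert-butyldimethylsilyl chloride, CC(C)(C)[Si](C)(C)Cl
Why: Both acidic groups are silylated, and the far more labile silyl ester is then hydrolysed selectively, leaving the aryl silyl ether.

Step 13
Reactants: 17 6α-allylic alcohol; 20 4-(tert-butyldimethylsilyloxy)benzoic acid
Product: 21 bis-silylated ester
Conditions: 20 (1.5 equiv), EDC·HCl (2 equiv), DMAP (2 equiv), CH2Cl2, 23 °C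
Reagents that add atoms: none
Why: Carbodiimide/DMAP (Steglich) esterification acylates the only free secondary alcohol; the tertiary C4 hydroxyl does not react, and C6 keeps its configuration because only the O–acyl bond is formed.

Step 14
Reactants: 21 bis-silylated ester
Product: 22 target CNP0146780.2
Conditions: Bu4NF (3 equiv), AcOH (3 equiv), THF, 0 → 23 °C
Reagents that add atoms: none
Why: Fluoride cleaves the alkyl triethylsilyl ether and the aryl tert-butyldimethylsilyl ether in one operation; acetic acid buffering keeps the phenoxide protonated and should suppress acyl migration or ester cleavage.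

## Compound list

1 | methyl 3-oxocyclopent-1-ene-1-carboxylate | COC(=O)C1=CC(=O)CC1 | starting material
2 | 3-methylbut-2-enal | CC(C)=CC=O | starting material
3 | methylzinc enolate of methyl (S)-1-methyl-3-oxocyclopentane-1-carboxylate (C4–O–Zn, C4=C5) | COC(=O)[C@@]1(C)CCC(O[Zn]C)=C1 | intermediate
4 | methylzinc aldolate: C4 ketone, C5 side chain CH(OZnCH3)CH=C(CH3)2 on the α-face cis to the ester, C6 epimers | COC(=O)[C@@]1(C)CCC(=O)[C@H]1C(O[Zn]C)C=C(C)C | intermediate
5 | cis-fused keto-lactone: C4 ketone, γ-lactone C10(=O)–O–C6 on the α-face, 1β-methyl, 5β-H, 2-methylprop-1-enyl on C6 (C6 epimers) | O=C1CC[C@]2(C)C(=O)OC(C=C(C)C)[C@H]12 | intermediate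
6 | lithium enolate of 5 (C4–O–Li, C3=C4) | [Li]OC1=CC[C@]2(C)C(=O)OC(C=C(C)C)[C@H]12 | intermediate
7 | enol triflate of 5 (C4–OTf, C3=C4) | O=S(=O)(OC1=CC[C@]2(C)C(=O)OC(C=C(C)C)[C@H]12)C(F)(F)F | intermediate
8 | lactone with 4-isopropyl C3=C4 alkene | CC(C)C1=CC[C@]2(C)C(=O)OC(C=C(C)C)[C@H]12 | intermediate
9 | diol: 4-isopropylcyclopent-3-ene with 1β-methyl, 1α-CH2OH (C10) and 5α-CH(OH)CH=C(CH3)2 (C6 epimers) | CC(C)C1=CC[C@](C)(CO)[C@@H]1C(O)C=C(C)C | intermediate
10 | hydroxy enone: as 9 with C6 ketone (3-methylbut-2-enoyl on C5α) and C10 primary alcohol | CC(C)C1=CC[C@](C)(CO)[C@@H]1C(=O)C=C(C)C | intermediate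
11 | keto-aldehyde: 1β-methyl, 1α-formyl, 5α-(3-methylbut-2-enoyl), 4-isopropyl C3=C4 alkene | CC(C)C1=CC[C@](C)(C=O)[C@@H]1C(=O)C=C(C)C | intermediate
12 | diol keto-aldehyde: 3β-OH, 4β-OH, 4α-isopropyl, 5α-(3-methylbut-2-enoyl), 1β-methyl, 1α-formyl | O[C@H]1C[C@](C)(C=O)[C@H](C(=O)C=C(C)C)[C@]1(O)C(C)C | intermediate
13 | 3β-acetate of 12 (key-step precursor; 4β-OH free) | CC(=O)O[C@H]1C[C@](C)(C=O)[C@H](C(=O)C=C(C)C)[C@]1(O)C(C)C | intermediate
14 | bis(trimethylsilyl) compound: C4–O–SiMe3 and 2-siloxydiene C6(OSiMe3)=C7–C8(CH3)=C9H2 (C6=C7 geometry not fixed) | CC(=O)O[C@H]1C[C@](C)(C=O)[C@H](C(O[Si](C)(C)C)=CC(C)=C)[C@]1(O[Si](C)(C)C)C(C)C | intermediate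
15 | cis-fused bicyclic hydroxy enone: C6 ketone, C7=C8 (8-methyl), 10β-OH, 3β-OAc, 4β-OH, 4α-isopropyl (key-step product) | CC(=O)O[C@H]1C[C@]2(C)[C@@H](O)CC(C)=CC(=O)[C@@H]2[C@]1(O)C(C)C | intermediate
16 | 10β-triethylsilyl ether of 15 | CC(=O)O[C@H]1C[C@]2(C)[C@@H](O[Si](CC)(CC)CC)CC(C)=CC(=O)[C@@H]2[C@]1(O)C(C)C | intermediate
17 | 6α-allylic alcohol (6S) | CC(=O)O[C@H]1C[C@]2(C)[C@@H](O[Si](CC)(CC)CC)CC(C)=C[C@H](O)[C@@H]2[C@]1(O)C(C)C | intermediate
18 | 4-hydroxybenzoic acid | O=C(O)c1ccc(O)cc1 | starting material
19 | tert-butyldimethylsilyl 4-(tert-butyldimethylsilyloxy)benzoate | CC(C)(C)[Si](C)(C)OC(=O)c1ccc(O[Si](C)(C)C(C)(C)C)cc1 | intermediate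
20 | 4-(tert-butyldimethylsilyloxy)benzoic acid | CC(C)(C)[Si](C)(C)Oc1ccc(C(=O)O)cc1 | intermediate
21 | 6α-[4-(tert-butyldimethylsilyloxy)benzoyloxy] 10β-triethylsilyl ether | CC(=O)O[C@H]1C[C@]2(C)[C@@H](O[Si](CC)(CC)CC)CC(C)=C[C@H](OC(=O)c3ccc(O[Si](C)(C)C(C)(C)C)cc3)[C@@H]2[C@]1(O)C(C)C | intermediate
22 | CNP0146780.2: 3β-acetoxy-4β,10β-dihydroxy-6α-(4-hydroxybenzoyloxy) cis-fused hydroazulene (1S,3S,4R,5R,6S,10S in the numbering used here) | CC(=O)O[C@H]1C[C@]2(C)[C@@H](O)CC(C)=C[C@H](OC(=O)c3ccc(O)cc3)[C@@H]2[C@]1(O)C(C)C | target

## Step count and least certain steps

Total: 14 steps. Longest linear sequence: 13 steps (steps 1–11, 13 and 14); step 12 is the side branch to 20.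

**Step 9 (key step).** The most likely failure is that the silyl dienol ether forms with the unproductive C6=C7 geometry and does not isomerise fast enough, so that ring closure stalls and desilylation or intermolecular aldol addition takes over. A second concern is facial selectivity at C10, which would have to be corrected by an oxidation–reduction sequence at that carbon.
Fallback (sets out from 13, returns at 15): the dienol ether 14 is made as in step 9 and cleaved with Bu4NF/AcOH at −78 °C, so that the liberated dienolate is protonated kinetically at C7. This gives the deconjugated β,γ-unsaturated keto-aldehyde F1. Me2AlCl then promotes an intramolecular carbonyl-ene (Prins-type) cyclisation in which the 1,1-disubstituted alkene terminus C9 adds to the C10 aldehyde, with no dienol geometry to satisfy. Loss of the acidic C7 proton gives 15; any exocyclic-methylene isomer F2 would be moved into conjugation with a catalytic amount of DBU.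

**Step 1.** Three things may go wrong: sluggish methyl transfer or insufficient enantiofacial control in the conjugate addition; aldol addition on the face cis to the C1 methyl without equilibration; and retro-aldol loss or dehydration of the aldolate while the mixture is warmed for lactonisation.
Fallback (sets out from 1, returns at 5): the conjugate addition is run alone and enolate 3 is trapped with Me3SiCl as the trimethylsilyl enol ether F3. A TiCl4-mediated Mukaiyama aldol addition to 2 at −78 °C gives the hydroxy keto ester F4 without any basic warming period. The cis isomer of F4 is then lactonised under neutral transesterification conditions (catalytic Ti(Oi-Pr)4, toluene, 60 °C) to 5.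

**Step 3.** The isopropyl–palladium intermediate may isomerise by β-hydride elimination and reinsertion, transferring n-propyl, or the hindered triflate may simply be reduced.
Fallback (sets out from 7, returns at 8): Suzuki–Miyaura coupling of 7 with isopropenylboronic acid pinacol ester (Pd(PPh3)4, K3PO4, dioxane/H2O) gives the diene F5. Hydrogenation with RhCl(PPh3)3 under H2 then saturates only the 1,1-disubstituted terminal alkene and leaves the trisubstituted C3=C4 and C7=C8 alkenes, giving 8.

**Step 11.** Facial selectivity of hydride delivery may be poor, because the angular methyl on the convex face competes with the hindrance of the concave face; attack from the α-face would give the 6β-alcohol.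
Fallback (sets out from 16, returns at 21): the 6β-alcohol F6 obtained from the reduction of 16 is esterified with 20 under Mitsunobu conditions (PPh3, diisopropyl azodicarboxylate, THF, 0 °C). This inverts C6 and gives 21 directly.

## Further compounds

F1 | step 9 | β,γ-unsaturated keto-aldehyde: as 13 but with a 3-methylbut-3-enoyl group on C5 | CC(=O)O[C@H]1C[C@](C)(C=O)[C@H](C(=O)CC(C)=C)[C@]1(O)C(C)C
F2 | step 9 | exocyclic-methylene isomer of 15 (C8=CH2, C7H2) | CC(=O)O[C@H]1C[C@]2(C)[C@@H](O)CC(=C)CC(=O)[C@@H]2[C@]1(O)C(C)C
F3 | step 1 | methyl (S)-1-methyl-3-(trimethylsilyloxy)cyclopent-2-ene-1-carboxylate | COC(=O)[C@@]1(C)CCC(O[Si](C)(C)C)=C1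
F4 | step 1 | hydroxy keto ester: methyl 2-(1-hydroxy-3-methylbut-2-enyl)-1-methyl-3-oxocyclopentane-1-carboxylate, side chain cis to the ester | COC(=O)[C@@]1(C)CCC(=O)[C@H]1C(O)C=C(C)C
F5 | step 3 | lactone with 4-isopropenyl C3=C4 diene | CC(=C)C1=CC[C@]2(C)C(=O)OC(C=C(C)C)[C@H]12
F6 | step 11 | 6β-allylic alcohol (C6 epimer of 17) | CC(=O)O[C@H]1C[C@]2(C)[C@@H](O[Si](CC)(CC)CC)CC(C)=C[C@@H](O)[C@@H]2[C@]1(O)C(C)C
A1 | alternative 1 | (S)-4-(tert-butyldimethylsilyloxy)-3-methylcyclohept-2-en-1-one | CC1=CC(=O)CCC[C@@H]1O[Si](C)(C)C(C)(C)C
A2 | alternative 1 | trimethyl(4-methylpenta-1,2-dien-3-yl)silane | C=C=C(C(C)C)[Si](C)(C)C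
A3 | alternative 1 | cis-fused bicyclic C6 ketone with 3-trimethylsilyl C3=C4 cyclopentene, 4-isopropyl and 10-silyloxy groups | C[Si](C)(C)C1C[C@]2(C)[C@@H](O[Si](C)(C)C(C)(C)C)CCCC(=O)[C@@H]2C=1C(C)C
A4 | alternative 2 | trans-fused methyl-decalin cis-hydroxy mesylate (C6 tertiary alcohol, C5 mesylate, C4 dioxolane, C10 silyl ether) | CS(=O)(=O)O[C@@H]1C2(OCCO2)CC[C@]3(C)[C@@H](O[Si](C)(C)C(C)(C)C)CCC[C@@]13O
A5 | alternative 2 | cis-fused hydroazulen-6-one with C4 dioxolane and C10 silyl ether | C1C[C@]2(C)[C@@H](O[Si](C)(C)C(C)(C)C)CCCC(=O)[C@@H]2C13OCCO3
A6 | alternative 3 | cyclopentenyl allylsilane (3β-trimethylsilyl, C4=C5, 4-isopropyl) with (Z)-enal chain on C1 | C[Si](C)(C)[C@H]1C[C@](C)([C@@H](O[Si](C)(C)C(C)(C)C)C/C(C)=C\C=O)C=C1C(C)C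
A7 | alternative 3 | cis-fused bicyclic 6α-allylic alcohol with C3=C4 and C7=C8 alkenes and C10 silyl ether | C1C[C@]2(C)[C@@H](O[Si](C)(C)C(C)(C)C)CC(C)=C[C@H](O)[C@@H]2C=1C(C)C
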